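**Retrosynthetic overview**
- Last C–C bond (bridge CH2 to ring B): a ring A sulfone loses sulfinate to give a methylidene trione, which the ring B phenol captures through carbon.
- Prenyl comes from allyl by cross-metathesis with 2-methylbut-2-ene.
- Key disconnection, quaternary carbon–allyl bond: the fully substituted ring A phenol is oxidised to a phenoxenium (enolonium-type) acceptor, so the normally nucleophilic ring carbon becomes electrophilic and is captured by allylSiMe3 under a chiral iodoarene catalyst. This dearomatises ring A and sets the only stereocentre.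
- Ring A arene from 2-methylphloroglucinol (C-acylation, then sulfonylmethylation, which blocks C5 and brings in the bridge carbon); ring B from phloroglucinol (C-acylation, 4-O-methylation).
- Ring order: no ring is built. Both rings are bought as arenes, ring A is dearomatised in step 5, and the two rings are joined in step 7.

Assumption: the stereocentre is (R) as encoded in the SMILES; because the facial sense of the new catalytic step cannot be predicted, the enantiomer of the iodoarene that delivers 13 is to be established on the first run.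

**Route**

Step 1
Reactants: 1 phloroglucinol (benzene-1,3,5-triol); 2 butanoyl chloride
Product: 3 1-(2,4,6-trihydroxyphenyl)butan-1-one
Conditions: AlCl3 (3.5 equiv), PhNO2, rt → 65 °C; 1 M HCl work-up
Reagents that add atoms: butanoyl chloride, CCCC(=O)Cl
Why: Friedel–Crafts C-acylation of the threefold-symmetric triol has no regiochemical issue and stops after one acyl group because the ketone deactivates the ring.

Step 2
Reactants: 3 1-(2,4,6-trihydroxyphenyl)butan-1-one; 4 dimethyl sulfate
Product: 5 1-(2,6-dihydroxy-4-methoxyphenyl)butan-1-one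
Conditions: Me2SO4 (1.0 equiv), K2CO3 (1.0 equiv), acetone, reflux
Reagents that add atoms: dimethyl sulfate, COS(=O)(=O)OC
Why: Williamson O-methylation with one equivalent of base takes the 4-OH, the most acidic hydroxyl and the only one not hydrogen-bonded to the ketone.

Step 3
Reactants: 6 2-methylbenzene-1,3,5-triol (2-methylphloroglucinol); 2 butanoyl chloride
Product: 7 1-(2,4,6-trihydroxy-3-methylphenyl)butan-1-one
Conditions: AlCl3 (3.5 equiv), PhNO2, rt → 65 °C; 1 M HCl work-up
Reagents that add atoms: butanoyl chloride, CCCC(=O)Cl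
Why: Friedel–Crafts C-acylation; the two free ring positions of 6 are equivalent, so a single mono-ketone forms.

Step 4
Reactants: 7 1-(2,4,6-trihydroxy-3-methylphenyl)butan-1-one; 8 formaldehyde (37% aqueous); 9 sodium 4-methylbenzenesulfinate
Product: 11 1-[2,4,6-trihydroxy-3-methyl-5-[(4-methylbenzenesulfonyl)methyl]phenyl]butan-1-one, via hydroxymethyl phenol 10 (not isolated)
Conditions: aq CH2O (1.1 equiv, slow addition), 4-MeC6H4SO2Na (3 equiv), HCO2H/H2O 1:1, rt
Reagents that add atoms: formaldehyde, C=O; sodium 4-methylbenzenesulfinate, [Na+].[O-]S(=O)c1ccc(C)cc1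
Why: Three-component Mannich-type sulfonylmethylation: the only free ring carbon is hydroxymethylated, acid-promoted loss of water follows, and excess sulfinate captures the benzylic carbon through sulfur; the sulfone blocks C5 for step 5 and is the leaving group in step 7.

Step 5
Reactants: 11 1-[2,4,6-trihydroxy-3-methyl-5-[(4-methylbenzenesulfonyl)methyl]phenyl]butan-1-one; 12 allyltrimethylsilane
Product: 13 (4S)-2-butanoyl-3,5-dihydroxy-4-methyl-6-[(4-methylbenzenesulfonyl)methyl]-4-(prop-2-en-1-yl)cyclohexa-2,5-dien-1-one
Conditions: C2-symmetric 2-iodo-1,3-bis[1-(mesitylcarbamoyl)ethoxy]benzene (15 mol%, enantiomer giving 13), mCPBA (1.2 equiv, added over 6 h), allylSiMe3 (4 equiv), CH2Cl2/(CF3)2CHOH 4:1, −20 °C; aq Na2S2O3 quench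
Reagents that add atoms: allyltrimethylsilane, C=CC[Si](C)(C)C
Why: Proposed new method: mCPBA oxidises the chiral aryl iodide to a trivalent-iodine species that binds the free 4-OH of 11 and turns the ring into a phenoxenium (enolonium-type) acceptor, electrophilic at C1, C3 and C5; C1 (acyl) and C5 (sulfonylmethyl) are deactivated and hindered, so the γ-carbon of the allylsilane attacks C3 (SE2', then loss of Me3Si) while the lactamide arms of the oxygen-bound iodine shield one face and fix the quaternary centre; the closest known reactions are the PhI(OAc)2-mediated oxidative dearomatisation of 2-alkylphenols with allylsilanes and the chiral-iodoarene/mCPBA-catalysed enantioselective dearomatising spirolactonisation of phenols.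

Step 6
Reactants: 13 (4S)-allyl dienone sulfone; 14 2-methylbut-2-ene
Product: 15 (4S)-2-butanoyl-3,5-dihydroxy-4-methyl-4-(3-methylbut-2-en-1-yl)-6-[(4-methylbenzenesulfonyl)methyl]cyclohexa-2,5-dien-1-one
Conditions: second-generation Grubbs catalyst RuCl2(=CHPh)(PCy3)(H2IMes) (5 mol%; H2IMes = 1,3-dimesitylimidazolidin-2-ylidene), 2-methylbut-2-ene/CH2Cl2 1:3, 40 °C, sealed tube
Reagents that add atoms: 2-methylbut-2-ene, CC=C(C)C
Why: Olefin cross-metathesis exchanges the terminal =CH2 of the allyl group for the isopropylidene of 2-methylbut-2-ene (large excess, propene lost), and neither the sulfone nor the quaternary centre is touched.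

Step 7
Reactants: 15 (4S)-prenyl dienone sulfone; 5 1-(2,6-dihydroxy-4-methoxyphenyl)butan-1-one
Product: 17 elaphopilosin A, via methylidene trione 16 (not isolated)
Conditions: 5 (2.5 equiv), Et3N (3 equiv), MeCN, rt → 50 °C, slow addition of 15; dilute HCl work-up
Reagents that add atoms: none
Why: Et3N deprotonates the acidic enol of 15, sulfinate leaves by E1cB to give the Michael acceptor 16, and the phenoxide of 5 (two equivalent free ring positions, used in excess) adds through carbon in a Friedel–Crafts-type conjugate addition; the stereocentre is not involved, and its descriptor changes from S to R only because the CIP priorities change.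

**Compound list**

1 | phloroglucinol (benzene-1,3,5-triol) | Oc1cc(O)cc(O)c1 | starting material
2 | butanoyl chloride | CCCC(=O)Cl | starting material
3 | 1-(2,4,6-trihydroxyphenyl)butan-1-one | CCCC(=O)c1c(O)cc(O)cc1O | intermediate
4 | dimethyl sulfate | COS(=O)(=O)OC | starting material
5 | 1-(2,6-dihydroxy-4-methoxyphenyl)butan-1-one (ring B unit) | CCCC(=O)c1c(O)cc(OC)cc1O | intermediate
6 | 2-methylbenzene-1,3,5-triol (2-methylphloroglucinol) | Cc1c(O)cc(O)cc1O | starting material
7 | 1-(2,4,6-trihydroxy-3-methylphenyl)butan-1-one | CCCC(=O)c1c(O)cc(O)c(C)c1O | intermediate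
8 | formaldehyde (37% aqueous) | C=O | starting material
9 | sodium 4-methylbenzenesulfinate | [Na+].[O-]S(=O)c1ccc(C)cc1 | starting material
10 | 1-[2,4,6-trihydroxy-3-(hydroxymethyl)-5-methylphenyl]butan-1-one | CCCC(=O)c1c(O)c(C)c(O)c(CO)c1O | intermediate (not isolated)
11 | 1-[2,4,6-trihydroxy-3-methyl-5-[(4-methylbenzenesulfonyl)methyl]phenyl]butan-1-one | CCCC(=O)c1c(O)c(C)c(O)c(CS(=O)(=O)c2ccc(C)cc2)c1O | intermediate
12 | allyltrimethylsilane | C=CC[Si](C)(C)C | starting material
13 | (4S)-2-butanoyl-3,5-dihydroxy-4-methyl-6-[(4-methylbenzenesulfonyl)methyl]-4-(prop-2-en-1-yl)cyclohexa-2,5-dien-1-one | CCCC(=O)C1=C(O)[C@](C)(CC=C)C(O)=C(CS(=O)(=O)c2ccc(C)cc2)C1=O | intermediate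
14 | 2-methylbut-2-ene | CC=C(C)C | starting material
15 | (4S)-2-butanoyl-3,5-dihydroxy-4-methyl-4-(3-methylbut-2-en-1-yl)-6-[(4-methylbenzenesulfonyl)methyl]cyclohexa-2,5-dien-1-one | CCCC(=O)C1=C(O)[C@](C)(CC=C(C)C)C(O)=C(CS(=O)(=O)c2ccc(C)cc2)C1=O | intermediate
16 | (6S)-4-butanoyl-5-hydroxy-6-methyl-2-methylidene-6-(3-methylbut-2-en-1-yl)cyclohex-4-ene-1,3-dione | CCCC(=O)C1=C(O)[C@](C)(CC=C(C)C)C(=O)C(=C)C1=O | intermediate (not isolated)
17 | elaphopilosin A, (4R)-2-butanoyl-6-[(3-butanoyl-2,4-dihydroxy-6-methoxyphenyl)methyl]-3,5-dihydroxy-4-methyl-4-(3-methylbut-2-en-1-yl)cyclohexa-2,5-dien-1-one | CCCC(=O)C1=C(O)[C@](C)(CC=C(C)C)C(O)=C(Cc2c(OC)cc(O)c(C(=O)CCC)c2O)C1=O | target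

**Step count and risks**

Total step count: 7. Longest linear sequence: 5 steps (steps 3, 4, 5, 6, 7 from 6); the ring B branch (steps 1, 2) joins in step 7.

Step 5 is the most likely to fail. The intermolecular, enantioselective carbon capture is without direct precedent; carboxylate may capture the ring instead of the allylsilane, the peracid may attack the alkenes, and the ee may be low. The fallback sets out from 11. Stoichiometric PhI(OAc)2 and allylSiMe3 in (CF3)2CHOH/CH2Cl2 at −40 °C, with no peracid and no chiral catalyst, give the racemic allyl dienone F1. F1 is resolved by preparative supercritical-fluid chromatography on a chiral stationary phase; the unwanted (4R)-enantiomer F2 is set aside and the (4S)-enantiomer comes back to the route at 13.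

Step 4 is the second risk. Free formaldehyde can join two molecules of 7 into a methylene-bridged dimer before sulfinate intervenes. The fallback sets out from 7. Eschenmoser's salt (CH2=NMe2+ I−) in MeCN at rt gives the Mannich base F3 with a preformed iminium electrophile and no free formaldehyde. Heating F3 with 4-MeC6H4SO2Na in AcOH/H2O at 80 °C exchanges the amine for sulfinate and comes back to the route at 11.

Step 7 is the third risk. The methylidene trione 16 can be captured by its own electron-rich prenyl alkene, and the product can be alkylated a second time on ring B. The fallback sets out from 13 (with 5) and changes the order of events. Compound 13 and excess 5 with Et3N in MeCN pass through the allyl methylidene trione F4, which is not isolated and carries a much less nucleophilic alkene, to give the allyl-bridged dimer F5. Cross-metathesis of F5 with 14 and the same ruthenium catalyst then comes back to the route at 17.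

**Further compounds**

F1 | step 5 | racemic 2-butanoyl-3,5-dihydroxy-4-methyl-6-[(4-methylbenzenesulfonyl)methyl]-4-(prop-2-en-1-yl)cyclohexa-2,5-dien-1-one | CCCC(=O)C1=C(O)C(C)(CC=C)C(O)=C(CS(=O)(=O)c2ccc(C)cc2)C1=O
F2 | step 5 | (4R)-2-butanoyl-3,5-dihydroxy-4-methyl-6-[(4-methylbenzenesulfonyl)methyl]-4-(prop-2-en-1-yl)cyclohexa-2,5-dien-1-one | CCCC(=O)C1=C(O)[C@@](C)(CC=C)C(O)=C(CS(=O)(=O)c2ccc(C)cc2)C1=O
F3 | step 4 | 1-[3-[(dimethylamino)methyl]-2,4,6-trihydroxy-5-methylphenyl]butan-1-one | CCCC(=O)c1c(O)c(C)c(O)c(CN(C)C)c1O
F4 | step 7 | (6S)-4-butanoyl-5-hydroxy-6-methyl-2-methylidene-6-(prop-2-en-1-yl)cyclohex-4-ene-1,3-dione | CCCC(=O)C1=C(O)[C@](C)(CC=C)C(=O)C(=C)C1=O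
F5 | step 7 | (4R)-2-butanoyl-6-[(3-butanoyl-2,4-dihydroxy-6-methoxyphenyl)methyl]-3,5-dihydroxy-4-methyl-4-(prop-2-en-1-yl)cyclohexa-2,5-dien-1-one | CCCC(=O)C1=C(O)[C@](C)(CC=C)C(O)=C(Cc2c(OC)cc(O)c(C(=O)CCC)c2O)C1=O
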